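## The problem

The target is an ester of two benzotropolones. The acid half is an epitheaflavic acid unit with its carboxyl on the seven-membered ring. The alcohol half is a theaflavin unit, and the acylated oxygen is the 3-hydroxyl of the chroman attached to its seven-membered ring. Each benzo ring also carries a flavan-3-ol at the carbon peri to the tropolone CH, so there are three cis-2,3-disubstituted chromans and six stereocentres, all (2R,3R) as in epicatechin. The three pairs are too far apart to control one another, so each needs reagent control. Within a pair the cis relation is the less stable one, and C2 is a benzylic aryl ether that can epimerise by ionisation. The tropolones are reducible and sensitive to nucleophiles, the phloroglucinol-type rings A are easily oxidised, and the fourteen free hydroxyls make the final compound labile; all oxygens therefore stay masked until one neutral last step. The enabling feature is the atom sequence C(=O)–C(OH)=CH–C(R)=CH of each seven-membered ring between its two benzo carbons: it is a 2-oxygenated inden-1-one (C1=O, C2–O, C3–H) with the two carbons of a terminal alkyne R–C≡CH inserted into the C2–C3 bond, R being the chromanyl group in one half and the carboxyl carbon in the other.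

## Retrosynthesis

**35 ⇒ 34.** All fourteen hydroxyls are masked as ten benzyl ethers and two diphenylmethylene ketals, so that one hydrogenolysis ends the synthesis. The ketal is chosen for the benzo-ring diol because it also differentiates the three oxygens of the starting arene.

**34 ⇒ 32 + 25.** The ester C–O bond is cut last. Forming it earlier would send a tropolone acid or a large acyl group through the photochemistry. The two halves, acid 32 and alcohol 25, are of similar size and come from the same indenone 16. The forward step must acylate an axial secondary hydroxyl next to a large substituent.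

**25 ⇒ 24 ⇒ 22 and 32 ⇒ 30 ⇒ 29 ⇒ 27.** Each tropolone is traced to a cyclobutene-fused indanone (22, 27) by re-forming the bond between the two ring-fusion carbons. In the forward sense, fluoride frees a tertiary alkoxide that breaks this bond; the adduct and the tropolone are valence isomers, so no oxidation is needed. The acidic tropolone hydroxyl is then benzylated selectively (24 → 25, 29 → 30), and the hydroxymethyl group of 30 is oxidised to the acid 32.

**22 ⇒ 16 + 21 and 27 ⇒ 16 + 26.** This is the key cut: the C2–CH and C3–C(R) bonds across the indenone double bond. Condensation routes or oxidation of a benzosuberone would need separate precursors for each half and later oxidation steps. Here one indenone 16 serves both halves, and alkyne 21 brings the complete third chroman with its stereocentres. The forward reaction must give head-to-tail orientation.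

**16 ⇒ 15 ⇒ 14 ⇒ 13 ⇒ 12.** The siloxyindenone is the enol silyl ether of dione 15, which can only enolise towards C3, so one regioisomer forms. The dione comes from indene 13 by dihydroxylation and oxidation, and the indene from the ortho-allyl styrene 12 by ring-closing metathesis. The position of the carbonyl is fixed by which arene carbon carries the vinyl group.

**12 ⇒ 11 ⇒ 10 ⇒ 9 ⇒ 7 + 8.** The benzo-side chroman is cut at C4–C4a and O1–C2. Forward, the phenol 8 is joined to the erythro epoxy alcohol 7 by Mitsunobu inversion, and the electron-rich ring then opens the terminal epoxide. This gives the cis chroman directly; the usual dihydroxylation route gives the trans isomer first and needs an oxidation–reduction to invert C3. The triflate is kept through these two steps because it tempers ionisation of the benzylic ether; the vinyl group is introduced afterwards (10 → 11).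

**7 ⇒ 6 ⇒ 5 ⇒ 4 ⇒ 3 ⇒ 2 ⇒ 1.** The arene needs ring B of a gallocatechin with one oxygen replaced by carbon and the adjacent CH also substituted. Degrading natural epigallocatechin would require the third ring-B hydroxyl to be told apart from the two ring-A hydroxyls, for which there is no reliable handle. The arene is therefore built from 1: the ketal leaves one hydroxyl free, its allyl ether rearranges to the only free ortho carbon, and the regenerated phenol becomes the triflate. Vinyl addition and kinetic resolution then give 7.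

**21 ⇒ 20 ⇒ 19 ⇒ 18 + 8, 18 ⇒ 17.** The ethynyl chroman is made by the same two-step pyran annulation, with ethynyl in place of aryl, from the resolved epoxy alcohol 18.

## Roads not taken

Alternative 1: The cut is in ring C of the benzo-side flavan of the acid half, at O1–C8a and C4–C4a. It leads back to 3,5-bis(benzyloxy)benzyne A1 and a syn α-benzyloxy-β-hydroxy aldehyde A2 that already carries the benzotropolone ester. Forward, CsF would generate A1, the benzylic alkoxide of A2 would add to it, and the aryl anion would close on the aldehyde to give the 4-hydroxy cis-flavan A3.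
- Merits: ring A arrives in one operation, addition to a 3-alkoxyaryne is regiochemically dependable, and both stereocentres come from an aldol that can be catalytic. On stereochemical economy it is better than the chosen plan, which loses half of 6 in a resolution.
- Weak points: it makes only the chroman, so the benzotropolone must already exist and survive fluoride and an aryl anion. A β-alkoxido aldehyde under basic fluoride is prone to retro-aldol cleavage and α-epimerisation. A3 has an extra benzylic hydroxyl whose removal passes through a cation next to the labile C2 ether.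
- Comparison: steps 7 and 8 give the 4-deoxy cis chroman directly under non-basic conditions and serve both chroman types. That generality is what the chosen plan sets against the resolution loss.

Alternative 2: The benzo ring of a benzosuberone is cut at the two bonds to its ring-fusion carbons. The diene is a 3-hydroxy-2-pyrone A4 carrying the protected flavan, the dienophile the β-keto vinyl sulfone A5 of a cycloheptenone ester. Forward, base-activated A4 would add to A5, and decarboxylation and loss of sulfinate would give the arene A6.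
- Merits: a thermal reaction with no photochemical equipment, and an orientation fixed by polar matching. This is more secure than the orientation of a triplet enone towards an alkyl alkyne, and on that point it is the better road.
- Weak points: A6 has a saturated seven-membered ring, so the tropolone still needs an α-hydroxylation and two dehydrogenations in the presence of electron-rich rings. A4 needs its own long synthesis. The route gives only the acid half.
- Comparison: the chosen plan reaches the tropolone oxidation level one step after the key step and uses one indenone for both halves.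

Alternative 3: The seven-membered ring of the acid half is formed last, on the full skeleton. The cut gives an ortho-formyl aryl diazoketone A7 and the propiolate ester A8 of the protected alcohol half. Forward, Rh2(OAc)4 would turn A7 into a carbonyl ylide that adds to the alkyne of A8, giving the oxygen-bridged adduct A9.
- Merits: the ester bond is made early with a small acid, which is clearly easier than step 26. Dipole and propiolate are electronically matched. The bridge holds the tropolone oxidation level.
- Weak points: the alcohol component of A8 is itself a benzotropolone, so a second ring synthesis is needed anyway. A rhodium carbenoid is generated next to many benzylic ethers and a tropone carbonyl, on the most valuable intermediate. Opening the bridge needs acid in the presence of the ketal and three benzylic C2–O bonds.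
- Comparison: the chosen plan runs its key step on half-sized fragments, with both partners recoverable, and uses one reaction type for both tropolones. The price is a less certain orientation.

Key step: step 19

Assumption: 1, 8, 17 and 26 are taken as purchasable; the configuration of the diol carbons of 14 and of the two ring-fusion carbons of 22, 23, 27 and 28 is left open because these centres become sp2 later.

Shorthand in names: Flv = (2R,3R)-3,5,7-tris(benzyloxy)chroman-2-yl; TBS = tert-butyldimethylsilyl; Bn = benzyl; indane numbering has C1 on the arene carbon next to the ketal oxygen; benzo[7]annulene numbering has C5 as the ketone carbon.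

## Steps

Step 1
Reactants: 1 3,4,5-trihydroxybenzaldehyde
Product: 2 7-hydroxy-2,2-diphenyl-1,3-benzodioxole-5-carbaldehyde
Conditions: Ph2CCl2, Ph2O, 175 °C
Reagents that add atoms: dichlorodiphenylmethane, ClC(Cl)(c1ccccc1)c1ccccc1
Why: Ketalisation of a pyrogallol: only two adjacent hydroxyls can close the dioxole, so the third stays free, and the symmetry of the ring allows one product only.

Step 2
Reactants: 2 7-hydroxy-2,2-diphenyl-1,3-benzodioxole-5-carbaldehyde
Product: 3 7-(allyloxy)-2,2-diphenyl-1,3-benzodioxole-5-carbaldehyde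
Conditions: allyl bromide, K2CO3, DMF, 25 °C
Reagents that add atoms: allyl bromide, C=CCBr
Why: Williamson ether synthesis on the single free phenol.

Step 3
Reactants: 3 7-(allyloxy)-2,2-diphenyl-1,3-benzodioxole-5-carbaldehyde
Product: 4 6-allyl-7-hydroxy-2,2-diphenyl-1,3-benzodioxole-5-carbaldehyde
Conditions: PhNEt2, 190 °C
Reagents that add atoms: none
Why: Aromatic Claisen rearrangement; one ortho position is blocked by the ketal oxygen, so the allyl group should migrate only to C6, between the phenol and the formyl carbon.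

Step 4
Reactants: 4 6-allyl-7-hydroxy-2,2-diphenyl-1,3-benzodioxole-5-carbaldehyde
Product: 5 6-allyl-2,2-diphenyl-7-(trifluoromethylsulfonyloxy)-1,3-benzodioxole-5-carbaldehyde
Conditions: Tf2O, pyridine, CH2Cl2, 0 °C
Reagents that add atoms: trifluoromethanesulfonic anhydride, O=S(=O)(OS(=O)(=O)C(F)(F)F)C(F)(F)F
Why: O-Sulfonylation of the phenol turns the oxygen that directed the Claisen step into a leaving group for later C–C coupling.

Step 5
Reactants: 5 6-allyl-2,2-diphenyl-7-(trifluoromethylsulfonyloxy)-1,3-benzodioxole-5-carbaldehyde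
Product: 6 (±)-1-[6-allyl-2,2-diphenyl-7-(trifluoromethylsulfonyloxy)-1,3-benzodioxol-5-yl]prop-2-en-1-ol
Conditions: CH2=CHMgBr, THF, −78 °C; aq. NH4Cl
Reagents that add atoms: vinylmagnesium bromide, C=C[Mg]Br
Why: Grignard addition to the aldehyde, which at −78 °C is much faster than attack on the aryl triflate; the carbinol is racemic.

Step 6
Reactants: 6 (±)-1-[6-allyl-2,2-diphenyl-7-(trifluoromethylsulfonyloxy)-1,3-benzodioxol-5-yl]prop-2-en-1-ol
Product: 7 (S)-[6-allyl-2,2-diphenyl-7-(trifluoromethylsulfonyloxy)-1,3-benzodioxol-5-yl][(2R)-oxiran-2-yl]methanol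
Conditions: Ti(OiPr)4 (15 mol %), L-(+)-DIPT (18 mol %), t-BuOOH (0.5 equiv), 4 Å MS, CH2Cl2, −20 °C
Reagents that add atoms: tert-butyl hydroperoxide, CC(C)(C)OO
Why: Sharpless kinetic resolution; with L-(+)-tartrate the (R)-carbinol is epoxidised fast and erythro-selectively, which sets the oxirane carbon as (R) beside the (S)-carbinol, and the limited oxidant leaves the (S)-alcohol and the other alkenes untouched.

Step 7
Reactants: 7 (S)-[6-allyl-2,2-diphenyl-7-(trifluoromethylsulfonyloxy)-1,3-benzodioxol-5-yl][(2R)-oxiran-2-yl]methanol; 8 3,5-bis(benzyloxy)phenol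
Product: 9 (2R)-2-[(R)-[6-allyl-2,2-diphenyl-7-(trifluoromethylsulfonyloxy)-1,3-benzodioxol-5-yl][3,5-bis(benzyloxy)phenoxy]methyl]oxirane
Conditions: PPh3, DIAD, toluene, 0 → 25 °C
Reagents that add atoms: none
Why: Mitsunobu etherification with inversion at the benzylic carbinol, which changes the erythro into the threo O,O relation that a cis chroman needs; the meta triflate should disfavour ionisation and so protect the inversion.

Step 8
Reactants: 9 (2R)-2-[(R)-[6-allyl-2,2-diphenyl-7-(trifluoromethylsulfonyloxy)-1,3-benzodioxol-5-yl][3,5-bis(benzyloxy)phenoxy]methyl]oxirane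
Product: 10 (2R,3R)-2-[6-allyl-2,2-diphenyl-7-(trifluoromethylsulfonyloxy)-1,3-benzodioxol-5-yl]-5,7-bis(benzyloxy)chroman-3-ol
Conditions: BF3·OEt2 (0.2 equiv), CH2Cl2, −78 → −30 °C
Reagents that add atoms: none
Why: Intramolecular Friedel–Crafts epoxy–arene cyclisation (6-endo); either of the two equivalent ortho carbons of the phloroglucinol-type ring attacks the terminal epoxide carbon, so both stereocentres are carried over unchanged and become C2 and C3 of the cis chroman.

Step 9
Reactants: 10 (2R,3R)-2-[6-allyl-2,2-diphenyl-7-(trifluoromethylsulfonyloxy)-1,3-benzodioxol-5-yl]-5,7-bis(benzyloxy)chroman-3-ol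
Product: 11 (2R,3R)-2-(6-allyl-2,2-diphenyl-7-vinyl-1,3-benzodioxol-5-yl)-5,7-bis(benzyloxy)chroman-3-ol
Conditions: Bu3SnCH=CH2, Pd(PPh3)4 (5 mol %), LiCl, 1,4-dioxane, 95 °C
Reagents that add atoms: tributyl(vinyl)stannane, C=C[Sn](CCCC)(CCCC)CCCC
Why: Stille coupling of an aryl triflate with a vinylstannane in the presence of chloride; the free secondary alcohol and the ketal are inert.

Step 10
Reactants: 11 (2R,3R)-2-(6-allyl-2,2-diphenyl-7-vinyl-1,3-benzodioxol-5-yl)-5,7-bis(benzyloxy)chroman-3-ol
Product: 12 (2R,3R)-2-(6-allyl-2,2-diphenyl-7-vinyl-1,3-benzodioxol-5-yl)-3,5,7-tris(benzyloxy)chroman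
Conditions: NaH, BnBr, Bu4NI (cat.), THF/DMF, 0 °C
Reagents that add atoms: benzyl bromide, BrCc1ccccc1
Why: Williamson benzylation of the secondary alcohol; it is done after the coupling so that no alkoxide meets the aryl triflate.

Step 11
Reactants: 12 (2R,3R)-2-(6-allyl-2,2-diphenyl-7-vinyl-1,3-benzodioxol-5-yl)-3,5,7-tris(benzyloxy)chroman
Product: 13 6,7-(diphenylmethylenedioxy)-4-Flv-indene with the CH2 group at C3 and the C1=C2 double bond
Conditions: RuCl2(=CHPh)(PCy3)(H2IMes) (second-generation Grubbs catalyst, 5 mol %), CH2Cl2, 40 °C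
Reagents that add atoms: none
Why: Ring-closing metathesis of an ortho-allyl styrene to the indene; the product is used at once so that the double bond does not migrate.

Step 12
Reactants: 13 6,7-(diphenylmethylenedioxy)-4-Flv-indene with the CH2 group at C3 and the C1=C2 double bond
Product: 14 cis-6,7-(diphenylmethylenedioxy)-4-Flv-indane-1,2-diol (both cis diastereomers)
Conditions: OsO4 (2 mol %), NMO, acetone/H2O, 25 °C
Reagents that add atoms: osmium tetroxide (catalytic oxygen carrier), O=[Os](=O)(=O)=O; N-methylmorpholine N-oxide, C[N+]1([O-])CCOCC1; water, O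
Why: Upjohn syn-dihydroxylation of the only remaining alkene; the facial outcome is irrelevant because both carbinol carbons are oxidised next.

Step 13
Reactants: 14 cis-6,7-(diphenylmethylenedioxy)-4-Flv-indane-1,2-diol (both cis diastereomers)
Product: 15 6,7-(diphenylmethylenedioxy)-4-Flv-indane-1,2-dione
Conditions: (COCl)2, DMSO, CH2Cl2, −78 °C; Et3N, −78 → −20 °C
Reagents that add atoms: none
Why: Double Swern oxidation of a vicinal diol to the 1,2-diketone without C–C cleavage; the enolisable dione is taken on directly.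

Step 14
Reactants: 15 6,7-(diphenylmethylenedioxy)-4-Flv-indane-1,2-dione
Product: 16 2-(tert-butyldimethylsilyloxy)-6,7-(diphenylmethylenedioxy)-4-Flv-inden-1-one
Conditions: TBSOTf, Et3N, CH2Cl2, −78 °C
Reagents that add atoms: tert-butyldimethylsilyl trifluoromethanesulfonate, CC(C)(C)[Si](C)(C)OS(=O)(=O)C(F)(F)F
Why: Soft enolisation and O-silylation; only the benzylic C3 hydrogens can be removed, so the enol silyl ether forms at O2 with the ketone left on C1.

Step 15
Reactants: 17 (±)-pent-1-en-4-yn-3-ol
Product: 18 (1S)-1-[(2R)-oxiran-2-yl]prop-2-yn-1-ol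
Conditions: Ti(OiPr)4 (15 mol %), L-(+)-DIPT (18 mol %), t-BuOOH (0.45 equiv), 4 Å MS, CH2Cl2, −20 °C; non-aqueous work-up
Reagents that add atoms: tert-butyl hydroperoxide, CC(C)(C)OO
Why: Sharpless kinetic resolution as in step 6: the (R)-carbinol gives the erythro epoxy alcohol, oxirane carbon (R) and carbinol (S); any enantiomeric leakage becomes a separable diastereomer once joined to enantiopure 16.

Step 16
Reactants: 18 (1S)-1-[(2R)-oxiran-2-yl]prop-2-yn-1-ol; 8 3,5-bis(benzyloxy)phenol
Product: 19 (2R)-2-[(1R)-1-[3,5-bis(benzyloxy)phenoxy]prop-2-yn-1-yl]oxirane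
Conditions: PPh3, DIAD, toluene, 0 → 25 °C
Reagents that add atoms: none
Why: Mitsunobu etherification with inversion at the propargylic carbinol, giving the threo relation needed for the cis chroman.

Step 17
Reactants: 19 (2R)-2-[(1R)-1-[3,5-bis(benzyloxy)phenoxy]prop-2-yn-1-yl]oxirane
Product: 20 (2R,3R)-5,7-bis(benzyloxy)-2-ethynylchroman-3-ol
Conditions: BF3·OEt2 (0.2 equiv), CH2Cl2, −78 → −30 °C
Reagents that add atoms: none
Why: Intramolecular Friedel–Crafts epoxy–arene cyclisation (6-endo) at the terminal epoxide carbon, as in step 8; both stereocentres are retained and end as the cis pair C2/C3.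

Step 18
Reactants: 20 (2R,3R)-5,7-bis(benzyloxy)-2-ethynylchroman-3-ol
Product: 21 (2R,3R)-5,7-bis(benzyloxy)-3-(tert-butyldimethylsilyloxy)-2-ethynylchroman
Conditions: TBSCl, imidazole, DMF, 25 °C
Reagents that add atoms: tert-butyldimethylsilyl chloride, CC(C)(C)[Si](C)(C)Cl
Why: Silylation of the secondary alcohol with a group that fluoride removes in step 20 together with the enol-derived silyl group.

Step 19
Reactants: 16 2-(tert-butyldimethylsilyloxy)-6,7-(diphenylmethylenedioxy)-4-Flv-inden-1-one; 21 (2R,3R)-5,7-bis(benzyloxy)-3-(tert-butyldimethylsilyloxy)-2-ethynylchroman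
Product: 22 cis-fused cyclobutene photoadduct: the indan-1-one of 16 with C2 (bearing OTBS) and C3 bridged by –CH=C(R)–, the CH on C2 and C(R) on C3, R = (2R,3R)-5,7-bis(benzyloxy)-3-(tert-butyldimethylsilyloxy)chroman-2-yl
Conditions: hν (405 nm LED), 21 (3 equiv), degassed CH2Cl2, −20 °C
Reagents that add atoms: none
Why: Light of 405 nm should be absorbed only by the siloxyindenone 16, whose triplet bonds to the unsubstituted alkyne carbon of 21 to give a 1,4-biradical that closes after spin inversion. The closest known reaction type is the (2+2) photocycloaddition of cyclopentenones and indenones with terminal alkynes to bicyclo[3.2.0]hept-6-en-2-ones. The four-membered ring is closed by radical–radical combination onto a five-membered ring and can therefore only be cis-fused. The two new ring-fusion stereocentres are fixed relative to each other by that ring strain; their sense relative to the flavan is not controlled and does not matter, because both become sp2 in step 20. The step needs head-to-tail orientation, alkyne CH to the siloxy carbon C2 and the chromanyl-bearing carbon to C3. Two features favour it: the polarisation of the excited enone (Corey's rule, nucleophilic alkyne terminus to the α-carbon), and the reluctance of the branched alkenyl radical to close onto the fully substituted C2. It also needs chemoselectivity: the 2-siloxy group, the peri flavanyl group and the excess alkyne suppress indenone dimerisation, and the product, an aryl ketone transparent at 405 nm, is spared the 1,3-acyl shift that scrambles such adducts under ultraviolet light. The six existing stereocentres are spectators, and excess 21 is recovered.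

Step 20
Reactants: 22 cis-fused cyclobutene photoadduct of 16 and 21
Product: 24 8-[(2R,3R)-5,7-bis(benzyloxy)-3-hydroxychroman-2-yl]-6-hydroxy-3,4-(diphenylmethylenedioxy)-1-Flv-5H-benzo[7]annulen-5-one, via desilylated cyclobutenoxide 23 (not isolated)
Conditions: Bu4NF (3 equiv), THF, 0 → 25 °C; AcOH
Reagents that add atoms: none
Why: Proposed new method: fluoride removes both silyl groups and the tertiary alkoxide on the ring-fusion carbon expels the neighbouring ring-fusion carbon as a carbanion that is benzylic, allylic and conjugated through the arene to the ketone, so the bond shared by the four- and five-membered rings should break heterolytically with release of cyclobutene strain and give the aromatic tropolonate at unchanged oxidation level; the closest known reaction types are the alkoxide-accelerated ring opening of cyclobutenols and the retro-aldol ring enlargement of de Mayo photoadducts, neither of which has been shown for a 1-oxido-bicyclo[3.2.0]hept-6-en-2-one giving a tropolone.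

Step 21
Reactants: 24 8-[(2R,3R)-5,7-bis(benzyloxy)-3-hydroxychroman-2-yl]-6-hydroxy-3,4-(diphenylmethylenedioxy)-1-Flv-5H-benzo[7]annulen-5-one
Product: 25 6-(benzyloxy)-8-[(2R,3R)-5,7-bis(benzyloxy)-3-hydroxychroman-2-yl]-3,4-(diphenylmethylenedioxy)-1-Flv-5H-benzo[7]annulen-5-one
Conditions: BnBr (1.2 equiv), K2CO3, acetone, 40 °C
Reagents that add atoms: benzyl bromide, BrCc1ccccc1
Why: O-Alkylation of the acidic tropolone hydroxyl with carbonate, which leaves the secondary alcohol free; only the ether that keeps the ketone next to the benzo ring preserves the benzene sextet, so one regioisomer is expected.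

Step 22
Reactants: 16 2-(tert-butyldimethylsilyloxy)-6,7-(diphenylmethylenedioxy)-4-Flv-inden-1-one; 26 tert-butyldimethyl(prop-2-yn-1-yloxy)silane
Product: 27 cis-fused cyclobutene photoadduct: as 22 with R = CH2OTBS on the alkene carbon bonded to C3
Conditions: hν (405 nm LED), 26 (10 equiv), degassed CH2Cl2, −20 °C
Reagents that add atoms: none
Why: Second use of the enone–alkyne (2+2) photocycloaddition of step 19 with a small propargylic ether, for which the same head-to-tail preference is expected; a large excess of the volatile alkyne suppresses indenone dimerisation.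

Step 23
Reactants: 27 cis-fused cyclobutene photoadduct of 16 and 26
Product: 29 6-hydroxy-8-(hydroxymethyl)-3,4-(diphenylmethylenedioxy)-1-Flv-5H-benzo[7]annulen-5-one, via desilylated cyclobutenoxide 28 (not isolated)
Conditions: Bu4NF (3 equiv), THF, 0 → 25 °C; AcOH
Reagents that add atoms: none
Why: Proposed new method: as in step 20, double desilylation gives a ring-fusion alkoxide whose benzylic and allylic carbanion leaving group should allow heterolysis of the shared cyclobutene bond to the tropolonate; the closest known reaction types are alkoxide-accelerated cyclobutenol opening and the de Mayo retro-aldol ring enlargement.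

Step 24
Reactants: 29 6-hydroxy-8-(hydroxymethyl)-3,4-(diphenylmethylenedioxy)-1-Flv-5H-benzo[7]annulen-5-one
Product: 30 6-(benzyloxy)-8-(hydroxymethyl)-3,4-(diphenylmethylenedioxy)-1-Flv-5H-benzo[7]annulen-5-one
Conditions: BnBr (1.2 equiv), K2CO3, acetone, 40 °C
Reagents that add atoms: benzyl bromide, BrCc1ccccc1
Why: Selective O-benzylation of the acidic tropolone hydroxyl in the presence of the primary alcohol, as in step 21.

Step 25
Reactants: 30 6-(benzyloxy)-8-(hydroxymethyl)-3,4-(diphenylmethylenedioxy)-1-Flv-5H-benzo[7]annulen-5-one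
Product: 32 6-(benzyloxy)-3,4-(diphenylmethylenedioxy)-1-Flv-5-oxo-5H-benzo[7]annulene-8-carboxylic acid, via aldehyde 31 (not isolated)
Conditions: TEMPO (20 mol %), PhI(OAc)2 (2.5 equiv), MeCN/H2O (1:1), 25 °C
Reagents that add atoms: water, O
Why: Oxoammonium oxidation of the allylic-type primary alcohol to the aldehyde, whose hydrate is oxidised on to the acid; no phenol is free, so the electron-rich rings are not attacked.

Step 26
Reactants: 32 6-(benzyloxy)-3,4-(diphenylmethylenedioxy)-1-Flv-5-oxo-5H-benzo[7]annulene-8-carboxylic acid; 25 6-(benzyloxy)-8-[(2R,3R)-5,7-bis(benzyloxy)-3-hydroxychroman-2-yl]-3,4-(diphenylmethylenedioxy)-1-Flv-5H-benzo[7]annulen-5-one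
Product: 34 fully protected target: the ester of acid 32 with the chroman 3-hydroxyl of 25, via mixed anhydride 33 (not isolated)
Conditions: 2,4,6-Cl3C6H2COCl, Et3N, THF, 25 °C; then 25, DMAP, toluene, 25 °C
Reagents that add atoms: none
Why: Yamaguchi esterification; DMAP attacks the less hindered acyl group of the mixed anhydride, and the acylpyridinium acylates the axial 3-hydroxyl with retention, as in the galloylation of protected cis-flavan-3-ols.

Step 27
Reactants: 34 fully protected target: the ester of acid 32 with the chroman 3-hydroxyl of 25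
Product: 35 CNP0315570.1, the (2R,3R)-chroman-3-yl ester of epitheaflavic acid with theaflavin
Conditions: H2 (1 atm), Pd(OH)2/C, THF/MeOH (1:1), 25 °C
Reagents that add atoms: none
Why: Hydrogenolysis of ten benzyl ethers and two benzylic diphenylmethylene ketals in one neutral step; the ester oxygen sits on a non-benzylic carbon and should be retained, and the reaction is stopped at the calculated hydrogen uptake to spare the tropolone rings.

## Compound list

1 | 3,4,5-trihydroxybenzaldehyde | O=Cc1cc(O)c(O)c(O)c1 | starting material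
2 | 7-hydroxy-2,2-diphenyl-1,3-benzodioxole-5-carbaldehyde | O=Cc1cc(O)c2OC(c3ccccc3)(c3ccccc3)Oc2c1 | intermediate
3 | 7-(allyloxy)-2,2-diphenyl-1,3-benzodioxole-5-carbaldehyde | O=Cc1cc(OCC=C)c2OC(c3ccccc3)(c3ccccc3)Oc2c1 | intermediate
4 | 6-allyl-7-hydroxy-2,2-diphenyl-1,3-benzodioxole-5-carbaldehyde | O=Cc1cc2OC(c3ccccc3)(c3ccccc3)Oc2c(O)c1CC=C | intermediate
5 | 6-allyl-2,2-diphenyl-7-(trifluoromethylsulfonyloxy)-1,3-benzodioxole-5-carbaldehyde | O=Cc1cc2OC(c3ccccc3)(c3ccccc3)Oc2c(OS(=O)(=O)C(F)(F)F)c1CC=C | intermediate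
6 | (±)-1-[6-allyl-2,2-diphenyl-7-(trifluoromethylsulfonyloxy)-1,3-benzodioxol-5-yl]prop-2-en-1-ol | C=CC(O)c1cc2OC(c3ccccc3)(c3ccccc3)Oc2c(OS(=O)(=O)C(F)(F)F)c1CC=C | intermediate
7 | (S)-[6-allyl-2,2-diphenyl-7-(trifluoromethylsulfonyloxy)-1,3-benzodioxol-5-yl][(2R)-oxiran-2-yl]methanol | O[C@@H](c1cc2OC(c3ccccc3)(c3ccccc3)Oc2c(OS(=O)(=O)C(F)(F)F)c1CC=C)[C@H]1CO1 | intermediate
8 | 3,5-bis(benzyloxy)phenol | Oc1cc(OCc2ccccc2)cc(OCc2ccccc2)c1 | starting material
9 | (2R)-2-[(R)-[6-allyl-2,2-diphenyl-7-(trifluoromethylsulfonyloxy)-1,3-benzodioxol-5-yl][3,5-bis(benzyloxy)phenoxy]methyl]oxirane | O(c1cc(OCc2ccccc2)cc(OCc2ccccc2)c1)[C@H](c1cc2OC(c3ccccc3)(c3ccccc3)Oc2c(OS(=O)(=O)C(F)(F)F)c1CC=C)[C@H]1CO1 | intermediate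
10 | (2R,3R)-2-[6-allyl-2,2-diphenyl-7-(trifluoromethylsulfonyloxy)-1,3-benzodioxol-5-yl]-5,7-bis(benzyloxy)chroman-3-ol | C=CCc1c(OS(=O)(=O)C(F)(F)F)c2OC(c3ccccc3)(c3ccccc3)Oc2cc1[C@H]1Oc2cc(OCc3ccccc3)cc(OCc3ccccc3)c2C[C@H]1O | intermediate
11 | (2R,3R)-2-(6-allyl-2,2-diphenyl-7-vinyl-1,3-benzodioxol-5-yl)-5,7-bis(benzyloxy)chroman-3-ol | C=CCc1c(C=C)c2OC(c3ccccc3)(c3ccccc3)Oc2cc1[C@H]1Oc2cc(OCc3ccccc3)cc(OCc3ccccc3)c2C[C@H]1O | intermediate
12 | (2R,3R)-2-(6-allyl-2,2-diphenyl-7-vinyl-1,3-benzodioxol-5-yl)-3,5,7-tris(benzyloxy)chroman | C=CCc1c(C=C)c2OC(c3ccccc3)(c3ccccc3)Oc2cc1[C@H]1Oc2cc(OCc3ccccc3)cc(OCc3ccccc3)c2C[C@H]1OCc1ccccc1 | intermediate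
13 | 6,7-(diphenylmethylenedioxy)-4-Flv-indene (CH2 at C3, C1=C2 double bond) | C1=Cc2c3OC(c4ccccc4)(c4ccccc4)Oc3cc([C@H]3Oc4cc(OCc5ccccc5)cc(OCc5ccccc5)c4C[C@H]3OCc3ccccc3)c2C1 | intermediate
14 | cis-6,7-(diphenylmethylenedioxy)-4-Flv-indane-1,2-diol (both cis diastereomers) | OC1C(O)c2c3OC(c4ccccc4)(c4ccccc4)Oc3cc([C@H]3Oc4cc(OCc5ccccc5)cc(OCc5ccccc5)c4C[C@H]3OCc3ccccc3)c2C1 | intermediate
15 | 6,7-(diphenylmethylenedioxy)-4-Flv-indane-1,2-dione | O=C1C(=O)c2c3OC(c4ccccc4)(c4ccccc4)Oc3cc([C@H]3Oc4cc(OCc5ccccc5)cc(OCc5ccccc5)c4C[C@H]3OCc3ccccc3)c2C1 | intermediate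
16 | 2-(tert-butyldimethylsilyloxy)-6,7-(diphenylmethylenedioxy)-4-Flv-inden-1-one | CC(C)(C)[Si](C)(C)OC1=Cc2c(C1=O)c1OC(c3ccccc3)(c3ccccc3)Oc1cc2[C@H]1Oc2cc(OCc3ccccc3)cc(OCc3ccccc3)c2C[C@H]1OCc1ccccc1 | intermediate
17 | (±)-pent-1-en-4-yn-3-ol | C=CC(O)C#C | starting material
18 | (1S)-1-[(2R)-oxiran-2-yl]prop-2-yn-1-ol | O[C@@H](C#C)[C@H]1CO1 | intermediate
19 | (2R)-2-[(1R)-1-[3,5-bis(benzyloxy)phenoxy]prop-2-yn-1-yl]oxirane | O(c1cc(OCc2ccccc2)cc(OCc2ccccc2)c1)[C@H](C#C)[C@H]1CO1 | intermediate
20 | (2R,3R)-5,7-bis(benzyloxy)-2-ethynylchroman-3-ol | O[C@@H]1Cc2c(OCc3ccccc3)cc(OCc3ccccc3)cc2O[C@@H]1C#C | intermediate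
21 | (2R,3R)-5,7-bis(benzyloxy)-3-(tert-butyldimethylsilyloxy)-2-ethynylchroman | CC(C)(C)[Si](C)(C)O[C@@H]1Cc2c(OCc3ccccc3)cc(OCc3ccccc3)cc2O[C@@H]1C#C | intermediate
22 | cis-fused cyclobutene photoadduct of 16 and 21 (OTBS on the ring-fusion carbon next to the ketone, silyloxychromanyl group on the alkene carbon next to the benzylic ring-fusion CH) | O=C1c2c3OC(c4ccccc4)(c4ccccc4)Oc3cc([C@H]3Oc4cc(OCc5ccccc5)cc(OCc5ccccc5)c4C[C@H]3OCc3ccccc3)c2C2C([C@H]3Oc4cc(OCc5ccccc5)cc(OCc5ccccc5)c4C[C@H]3O[Si](C)(C)C(C)(C)C)=CC12O[Si](C)(C)C(C)(C)C | intermediate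
23 | desilylated cyclobutenol of 22, formed as its alkoxide | O=C1c2c3OC(c4ccccc4)(c4ccccc4)Oc3cc([C@H]3Oc4cc(OCc5ccccc5)cc(OCc5ccccc5)c4C[C@H]3OCc3ccccc3)c2C2C([C@H]3Oc4cc(OCc5ccccc5)cc(OCc5ccccc5)c4C[C@H]3O)=CC12O | intermediate (not isolated)
24 | 8-[(2R,3R)-5,7-bis(benzyloxy)-3-hydroxychroman-2-yl]-6-hydroxy-3,4-(diphenylmethylenedioxy)-1-Flv-5H-benzo[7]annulen-5-one | O[C@@H]1Cc2c(OCc3ccccc3)cc(OCc3ccccc3)cc2O[C@@H]1c1cc(O)c(=O)c2c3OC(c4ccccc4)(c4ccccc4)Oc3cc([C@H]3Oc4cc(OCc5ccccc5)cc(OCc5ccccc5)c4C[C@H]3OCc3ccccc3)c2c1 | intermediate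
25 | 6-(benzyloxy)-8-[(2R,3R)-5,7-bis(benzyloxy)-3-hydroxychroman-2-yl]-3,4-(diphenylmethylenedioxy)-1-Flv-5H-benzo[7]annulen-5-one | O[C@@H]1Cc2c(OCc3ccccc3)cc(OCc3ccccc3)cc2O[C@@H]1c1cc(OCc2ccccc2)c(=O)c2c3OC(c4ccccc4)(c4ccccc4)Oc3cc([C@H]3Oc4cc(OCc5ccccc5)cc(OCc5ccccc5)c4C[C@H]3OCc3ccccc3)c2c1 | intermediate
26 | tert-butyldimethyl(prop-2-yn-1-yloxy)silane | C#CCO[Si](C)(C)C(C)(C)C | starting material
27 | cis-fused cyclobutene photoadduct of 16 and 26 (CH2OTBS on the alkene carbon next to the benzylic ring-fusion CH) | O=C1c2c3OC(c4ccccc4)(c4ccccc4)Oc3cc([C@H]3Oc4cc(OCc5ccccc5)cc(OCc5ccccc5)c4C[C@H]3OCc3ccccc3)c2C2C(CO[Si](C)(C)C(C)(C)C)=CC12O[Si](C)(C)C(C)(C)C | intermediate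
28 | desilylated cyclobutenol of 27, formed as its alkoxide | O=C1c2c3OC(c4ccccc4)(c4ccccc4)Oc3cc([C@H]3Oc4cc(OCc5ccccc5)cc(OCc5ccccc5)c4C[C@H]3OCc3ccccc3)c2C2C(CO)=CC12O | intermediate (not isolated)
29 | 6-hydroxy-8-(hydroxymethyl)-3,4-(diphenylmethylenedioxy)-1-Flv-5H-benzo[7]annulen-5-one | OCc1cc(O)c(=O)c2c3OC(c4ccccc4)(c4ccccc4)Oc3cc([C@H]3Oc4cc(OCc5ccccc5)cc(OCc5ccccc5)c4C[C@H]3OCc3ccccc3)c2c1 | intermediate
30 | 6-(benzyloxy)-8-(hydroxymethyl)-3,4-(diphenylmethylenedioxy)-1-Flv-5H-benzo[7]annulen-5-one | OCc1cc(OCc2ccccc2)c(=O)c2c3OC(c4ccccc4)(c4ccccc4)Oc3cc([C@H]3Oc4cc(OCc5ccccc5)cc(OCc5ccccc5)c4C[C@H]3OCc3ccccc3)c2c1 | intermediate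
31 | 6-(benzyloxy)-3,4-(diphenylmethylenedioxy)-1-Flv-5-oxo-5H-benzo[7]annulene-8-carbaldehyde | O=Cc1cc(OCc2ccccc2)c(=O)c2c3OC(c4ccccc4)(c4ccccc4)Oc3cc([C@H]3Oc4cc(OCc5ccccc5)cc(OCc5ccccc5)c4C[C@H]3OCc3ccccc3)c2c1 | intermediate (not isolated)
32 | 6-(benzyloxy)-3,4-(diphenylmethylenedioxy)-1-Flv-5-oxo-5H-benzo[7]annulene-8-carboxylic acid | O=C(O)c1cc(OCc2ccccc2)c(=O)c2c3OC(c4ccccc4)(c4ccccc4)Oc3cc([C@H]3Oc4cc(OCc5ccccc5)cc(OCc5ccccc5)c4C[C@H]3OCc3ccccc3)c2c1 | intermediate
33 | mixed anhydride of 32 with 2,4,6-trichlorobenzoic acid | O=C(OC(=O)c1c(Cl)cc(Cl)cc1Cl)c1cc(OCc2ccccc2)c(=O)c2c3OC(c4ccccc4)(c4ccccc4)Oc3cc([C@H]3Oc4cc(OCc5ccccc5)cc(OCc5ccccc5)c4C[C@H]3OCc3ccccc3)c2c1 | intermediate (not isolated)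
34 | fully protected target: ester of acid 32 with the chroman 3-hydroxyl of 25 | O=C(O[C@@H]1Cc2c(OCc3ccccc3)cc(OCc3ccccc3)cc2O[C@@H]1c1cc(OCc2ccccc2)c(=O)c2c3OC(c4ccccc4)(c4ccccc4)Oc3cc([C@H]3Oc4cc(OCc5ccccc5)cc(OCc5ccccc5)c4C[C@H]3OCc3ccccc3)c2c1)c1cc(OCc2ccccc2)c(=O)c2c3OC(c4ccccc4)(c4ccccc4)Oc3cc([C@H]3Oc4cc(OCc5ccccc5)cc(OCc5ccccc5)c4C[C@H]3OCc3ccccc3)c2c1 | intermediate
35 | CNP0315570.1 | O=C(O[C@@H]1Cc2c(O)cc(O)cc2O[C@@H]1c1cc(O)c(=O)c2c(O)c(O)cc([C@H]3Oc4cc(O)cc(O)c4C[C@H]3O)c2c1)c1cc(O)c(=O)c2c(O)c(O)cc([C@H]3Oc4cc(O)cc(O)c4C[C@H]3O)c2c1 | target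

## Step count and risks

Total: 27 steps. Longest linear sequence: 20 steps (steps 1–14, 22–25, 26, 27).

**Step 20 (new method).** The most likely failure is desilylation without ring opening, or the tertiary α-keto alkoxide rearranging by an acyloin-type shift before the ring-fusion bond breaks, since heterolysis to a carbanion with no carbonyl directly attached is untested. Fallback: starting from 22, the intact bis-silyl ether is heated (o-dichlorobenzene, 170 °C). This is the known thermal cyclobutene ring opening of enone–alkyne photoadducts to cyclohepta-2,4-dienones, which here needs no alkoxide. It should give the silyl tropolone ether F1, and Bu4NF/AcOH then cleaves both silyl ethers to rejoin the route at 24.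

**Step 23 (new method).** The same failure is possible, with the added chance that the primary alkoxide interferes. Fallback: starting from 27, thermal ring opening as above gives the bis-silyl hydroxymethyl tropolone ether F2, and Bu4NF/AcOH returns to 29.

**Step 19 (key step).** The bulky chroman alkyne, which also offers an abstractable propargylic α-oxy hydrogen, may add slowly and in both orientations, so that indenone dimerisation and hydrogen abstraction compete and the head-to-tail adduct is a minor product. Fallback: the third chroman is built after the ring expansion instead of being carried through the photoreaction.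
- It starts from 30 (steps 22–24 use only the small alkyne 26). Dess–Martin periodinane stops at aldehyde 31.
- CH2=CHBr with CrCl2 and catalytic NiCl2 in DMF adds vinyl to the aldehyde only (a Grignard reagent would attack the alkoxytropone), giving the allylic alcohol F3 as a carbinol epimer mixture.
- Titanium–L-(+)-tartrate/t-BuOOH epoxidises the (R)-carbinol epimer to the erythro epoxy alcohol F4.
- Mitsunobu coupling with 8 gives the aryl ether F5, and BF3·OEt2 closes the pyran to rejoin the route at 25.

**Step 13.** The cis-diol may suffer C–C cleavage, or the enolisable 1,2-dione may hydrate and self-condense before it is silylated. Fallback: starting from 14, MnO2 oxidises only the benzylic alcohol to the ketol F6; TBSCl/imidazole gives the silyl ether F7; dehydrogenation with IBX (DMSO/toluene, 70 °C) introduces the C2=C3 double bond and returns to 16 without a free dione.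

**Step 6.** The rate difference between the enantiomers of the ortho-substituted carbinol may be too small, so the epoxy alcohol forms with low enantiomeric purity; half the material is lost in any case. Fallback: starting from 5, catalytic enantioselective vinylation with Zn(CH=CH2)2 and a chiral amino alcohol gives the (R)-allylic alcohol F8. The same titanium–tartrate system, now matched and with a full equivalent of oxidant, epoxidises it completely to 7.

**Step 27.** Removing twelve protecting groups may be accompanied by hydrogenation of the tropolone rings or hydrogenolysis of the benzylic C2–O1 bonds. Fallback: starting from 34, Lewis-acid dealkylation with BCl3 and pentamethylbenzene (CH2Cl2, −78 °C) cleaves the benzyl ethers and ketals without hydrogen and gives 35 directly; no new compound is involved.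

## Further compounds

F1 | step 20 | 8-[(2R,3R)-5,7-bis(benzyloxy)-3-(tert-butyldimethylsilyloxy)chroman-2-yl]-6-(tert-butyldimethylsilyloxy)-3,4-(diphenylmethylenedioxy)-1-Flv-5H-benzo[7]annulen-5-one | CC(C)(C)[Si](C)(C)O[C@@H]1Cc2c(OCc3ccccc3)cc(OCc3ccccc3)cc2O[C@@H]1c1cc(O[Si](C)(C)C(C)(C)C)c(=O)c2c3OC(c4ccccc4)(c4ccccc4)Oc3cc([C@H]3Oc4cc(OCc5ccccc5)cc(OCc5ccccc5)c4C[C@H]3OCc3ccccc3)c2c1
F2 | step 23 | 6-(tert-butyldimethylsilyloxy)-8-[(tert-butyldimethylsilyloxy)methyl]-3,4-(diphenylmethylenedioxy)-1-Flv-5H-benzo[7]annulen-5-one | CC(C)(C)[Si](C)(C)OCc1cc(O[Si](C)(C)C(C)(C)C)c(=O)c2c3OC(c4ccccc4)(c4ccccc4)Oc3cc([C@H]3Oc4cc(OCc5ccccc5)cc(OCc5ccccc5)c4C[C@H]3OCc3ccccc3)c2c1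
F3 | step 19 | 6-(benzyloxy)-8-(1-hydroxyprop-2-en-1-yl)-3,4-(diphenylmethylenedioxy)-1-Flv-5H-benzo[7]annulen-5-one (carbinol epimers) | C=CC(O)c1cc(OCc2ccccc2)c(=O)c2c3OC(c4ccccc4)(c4ccccc4)Oc3cc([C@H]3Oc4cc(OCc5ccccc5)cc(OCc5ccccc5)c4C[C@H]3OCc3ccccc3)c2c1
F4 | step 19 | 6-(benzyloxy)-8-[(S)-hydroxy[(2R)-oxiran-2-yl]methyl]-3,4-(diphenylmethylenedioxy)-1-Flv-5H-benzo[7]annulen-5-one | O[C@@H](c1cc(OCc2ccccc2)c(=O)c2c3OC(c4ccccc4)(c4ccccc4)Oc3cc([C@H]3Oc4cc(OCc5ccccc5)cc(OCc5ccccc5)c4C[C@H]3OCc3ccccc3)c2c1)[C@H]1CO1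
F5 | step 19 | 6-(benzyloxy)-8-[(R)-[3,5-bis(benzyloxy)phenoxy][(2R)-oxiran-2-yl]methyl]-3,4-(diphenylmethylenedioxy)-1-Flv-5H-benzo[7]annulen-5-one | O(c1cc(OCc2ccccc2)cc(OCc2ccccc2)c1)[C@H](c1cc(OCc2ccccc2)c(=O)c2c3OC(c4ccccc4)(c4ccccc4)Oc3cc([C@H]3Oc4cc(OCc5ccccc5)cc(OCc5ccccc5)c4C[C@H]3OCc3ccccc3)c2c1)[C@H]1CO1
F6 | step 13 | 2-hydroxy-6,7-(diphenylmethylenedioxy)-4-Flv-indan-1-one (C2 epimers) | OC1C(=O)c2c3OC(c4ccccc4)(c4ccccc4)Oc3cc([C@H]3Oc4cc(OCc5ccccc5)cc(OCc5ccccc5)c4C[C@H]3OCc3ccccc3)c2C1
F7 | step 13 | 2-(tert-butyldimethylsilyloxy)-6,7-(diphenylmethylenedioxy)-4-Flv-indan-1-one (C2 epimers) | CC(C)(C)[Si](C)(C)OC1C(=O)c2c3OC(c4ccccc4)(c4ccccc4)Oc3cc([C@H]3Oc4cc(OCc5ccccc5)cc(OCc5ccccc5)c4C[C@H]3OCc3ccccc3)c2C1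
F8 | step 6 | (R)-1-[6-allyl-2,2-diphenyl-7-(trifluoromethylsulfonyloxy)-1,3-benzodioxol-5-yl]prop-2-en-1-ol | O[C@H](C=C)c1cc2OC(c3ccccc3)(c3ccccc3)Oc2c(OS(=O)(=O)C(F)(F)F)c1CC=C
F0 | step 27 | none | none
A1 | alternative 1 | 3,5-bis(benzyloxy)benzyne | C1#CC(OCc2ccccc2)=CC(OCc2ccccc2)=C1
A2 | alternative 1 | syn α-benzyloxy-β-hydroxy aldehyde carrying the protected benzotropolone methyl ester | O=C[C@@H](OCc1ccccc1)[C@H](O)c1cc(OCc2ccccc2)c(OCc2ccccc2)c2c(=O)c(OCc3ccccc3)cc(C(=O)OC)cc12
A3 | alternative 1 | protected epitheaflavic methyl ester with a 4-hydroxy cis-flavan | COC(=O)c1cc(OCc2ccccc2)c(=O)c2c(OCc3ccccc3)c(OCc3ccccc3)cc([C@H]3Oc4cc(OCc5ccccc5)cc(OCc5ccccc5)c4C(O)[C@H]3OCc3ccccc3)c2c1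
A4 | alternative 2 | 4-(benzyloxy)-3-hydroxy-6-[(2S,3R)-3,5,7-tris(benzyloxy)chroman-2-yl]-2H-pyran-2-one | O=c1oc([C@H]2Oc3cc(OCc4ccccc4)cc(OCc4ccccc4)c3C[C@H]2OCc2ccccc2)cc(OCc2ccccc2)c1O
A5 | alternative 2 | methyl 4-oxo-5-(phenylsulfonyl)cyclohept-5-ene-1-carboxylate | COC(=O)C1CCC(=O)C(S(=O)(=O)c2ccccc2)=CC1
A6 | alternative 2 | benzosuberone ester with the fully substituted benzo ring and cis-flavan | COC(=O)C1CCC(=O)c2c(O)c(OCc3ccccc3)cc([C@H]3Oc4cc(OCc5ccccc5)cc(OCc5ccccc5)c4C[C@H]3OCc3ccccc3)c2C1
A7 | alternative 3 | ortho-formyl aryl diazomethyl ketone carrying the ketal and Flv | [N-]=[N+]=CC(=O)c1c(C=O)c([C@H]2Oc3cc(OCc4ccccc4)cc(OCc4ccccc4)c3C[C@H]2OCc2ccccc2)cc2OC(c3ccccc3)(c3ccccc3)Oc12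
A8 | alternative 3 | propiolate ester of benzyl- and silyl-protected theaflavin | C#CC(=O)O[C@@H]1Cc2c(OCc3ccccc3)cc(OCc3ccccc3)cc2O[C@@H]1c1cc(OCc2ccccc2)c(=O)c2c(OCc3ccccc3)c(OCc3ccccc3)cc([C@H]3Oc4cc(OCc5ccccc5)cc(OCc5ccccc5)c4C[C@H]3O[Si](C)(C)C(C)(C)C)c2c1
A9 | alternative 3 | oxygen-bridged benzocycloheptadienone ester, full protected skeleton | O=C1C2C=C(C(=O)O[C@@H]3Cc4c(OCc5ccccc5)cc(OCc5ccccc5)cc4O[C@@H]3c3cc(OCc4ccccc4)c(=O)c4c(OCc5ccccc5)c(OCc5ccccc5)cc([C@H]5Oc6cc(OCc7ccccc7)cc(OCc7ccccc7)c6C[C@H]5O[Si](C)(C)C(C)(C)C)c4c3)C(O2)c2c([C@H]3Oc4cc(OCc5ccccc5)cc(OCc5ccccc5)c4C[C@H]3OCc3ccccc3)cc3OC(c4ccccc4)(c4ccccc4)Oc3c21
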